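**Plan**

1. Retrosynthesis, first cut: the C8''–C7'' bond of the arylglycerol unit, between the carbon that carries the syringyl ether oxygen and CH2OH and the benzylic carbinol carbon of the terminal guaiacyl ring. The ArO–CH(CH2OH)–CH(OH)Ar array is a reduced anti-aldol pattern: the α-oxygen and the C9'' hydroxymethyl (a reduced formyl group) make the left half an α-aryloxyacetaldehyde enamine donor, and C7'' on the guaiacyl ring is the carbonyl carbon of a non-enolisable benzaldehyde.
2. Second cut: the two benzylic C–O bonds (C7–O, C7'–O) of the 3,7-dioxabicyclo[3.3.0]octane, opening both tetrahydrofuran rings to an acyclic tetraol. Third cut: C7–C8 and C8'–C7' of that tetraol, by a dithiane conjugate addition/aldol on a chiral 5-alkoxybutenolide.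
3. Forward: butenolide → trans,trans-lactone → aryl ketone → tetraol → both tetrahydrofuran rings in one operation → allyl ether cut to OCH2CHO → cross-aldol with a vanillin ester and reduction in the same flask → removal of pivalate and silyl group.
4. Stereochemistry: C8 and C8' (both R) come from the menthyloxy acetal carbon of the butenolide (anti,anti addition). C7 and C7' (both S) come from exo capture of benzylic cations on the cis-fused bicycle. C8'' (R) and C7'' (S) come from L-proline in the anti-selective enamine aldol.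

Key step: step 10

Remark: (5R)-5-(l-menthyloxy)-2(5H)-furanone 6 is taken as a purchasable chiral butenolide; lignan locants are used (C7 benzylic, C8 branching, C9 oxymethylene; guaiacyl half of the furofuran unprimed, syringyl half primed, arylglycerol unit doubly primed).

**Step 1**
Reactants: 1 vanillin
Product: 2 2-(4-hydroxy-3-methoxyphenyl)-1,3-dithiane
Conditions: HS(CH2)3SH, BF3·OEt2 (cat.), CH2Cl2, 0 °C → rt
Reagents that add atoms: 1,3-propanedithiol SCCCS
Why: Lewis acid-catalysed dithioacetalisation of an aromatic aldehyde (first stage of the Corey–Seebach umpolung) is selective for the formyl group and tolerates the free phenol; no stereocentre is formed.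

**Step 2**
Reactants: 2 2-(4-hydroxy-3-methoxyphenyl)-1,3-dithiane
Product: 3 2-(3-methoxy-4-triisopropylsilyloxyphenyl)-1,3-dithiane
Conditions: TIPSCl, imidazole, DMF, rt
Reagents that add atoms: chlorotriisopropylsilane CC(C)[Si](Cl)(C(C)C)C(C)C
Why: Imidazole-promoted silylation of the phenol gives a bulky aryl silyl ether that should survive n-BuLi, LiAlH4, MsCl/pyridine and periodate later in the route; no stereocentre is formed.

**Step 3**
Reactants: 4 syringaldehyde
Product: 5 4-allyloxy-3,5-dimethoxybenzaldehyde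
Conditions: allyl bromide, K2CO3, DMF, 60 °C
Reagents that add atoms: allyl bromide C=CCBr
Why: Williamson ether synthesis on the acidic syringyl phenol installs the allyl group as a masked OCH2CHO unit; no stereocentre is formed.

**Step 4**
Reactants: 3 2-(3-methoxy-4-triisopropylsilyloxyphenyl)-1,3-dithiane; 6 (5R)-5-(l-menthyloxy)-2(5H)-furanone; 5 4-allyloxy-3,5-dimethoxybenzaldehyde
Product: 9 tandem adduct (3S,4R,5R)-3-[(4-allyloxy-3,5-dimethoxyphenyl)(hydroxy)methyl]-5-(l-menthyloxy)-4-[2-(3-methoxy-4-triisopropylsilyloxyphenyl)-1,3-dithian-2-yl]dihydrofuran-2(3H)-one (carbinol carbon as epimer mixture), via 2-lithiodithiane 7 (not isolated), via lithium lactone enolate 8 (not isolated)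
Conditions: n-BuLi, THF, −78 → −30 °C; 6, −78 °C; 5, −78 °C; AcOH, −78 °C
Reagents that add atoms: none
Why: Corey–Seebach acyl-anion chemistry in a tandem Michael addition/aldol: the soft lithiated aryl dithiane should add 1,4 to the butenolide anti to the menthyloxy group at the acetal carbon (setting lactone C4, the future C8, as R), and the lactone enolate should be trapped by aldehyde 5 anti to the new C4 substituent (setting lactone C3, the future C8', as S), while the carbinol epimer mixture is erased in step 7.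

**Step 5**
Reactants: 9 tandem adduct
Product: 10 keto lactone (3S,4R,5R)-3-[(4-allyloxy-3,5-dimethoxyphenyl)(hydroxy)methyl]-5-(l-menthyloxy)-4-(3-methoxy-4-triisopropylsilyloxybenzoyl)dihydrofuran-2(3H)-one (carbinol carbon as epimer mixture)
Conditions: MeI, CaCO3, MeCN/H2O (4:1), 45 °C
Reagents that add atoms: water O
Why: Alkylative hydrolysis of the dithiane (S-methylation, then ring opening by water) unmasks the aryl ketone under buffered, near-neutral conditions that should spare the allyl ether, the silyl ether and the acetal-lactone and avoid the divalent mercury salts that would attack the alkene; the lactone stereocentres are not touched.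

**Step 6**
Reactants: 10 keto lactone
Product: 11 tetraol (2R,3R)-2-[(4-allyloxy-3,5-dimethoxyphenyl)(hydroxy)methyl]-3-[hydroxy(3-methoxy-4-triisopropylsilyloxyphenyl)methyl]butane-1,4-diol (both carbinol carbons as epimer mixtures)
Conditions: LiAlH4, THF, 0 °C → rt
Reagents that add atoms: none
Why: LiAlH4 reduction of the ketone, of the lactone carbonyl and of the aldehyde released when the reduced acetal-lactone collapses with loss of menthoxide gives the tetraol and frees the auxiliary alcohol; C8 and C8' are fixed once the carbonyl groups are gone and the new carbinol centres need no control.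

**Step 7**
Reactants: 11 tetraol
Product: 12 furofuran (1S,3aR,4S,6aR)-1-(4-allyloxy-3,5-dimethoxyphenyl)-4-(3-methoxy-4-triisopropylsilyloxyphenyl)tetrahydro-1H,3H-furo[3,4-c]furan
Conditions: MsCl (2.2 equiv), pyridine, 0 °C → rt
Reagents that add atoms: none
Why: Double cycloetherification by sulfonate activation: the p-oxygenated benzylic carbinols should ionise on mesylation to quinoid benzylic cations that are captured 5-exo-trig by the CH2OH on the neighbouring branch carbon, the fixed (8R,8'R) pair enforcing the cis ring fusion and kinetic capture placing each aryl group exo (7S,7'S), so the carbinol epimers should converge on one furofuran.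

**Step 8**
Reactants: 12 furofuran allyl ether
Product: 14 aryloxyacetaldehyde 2-{4-[(1S,3aR,4S,6aR)-4-(3-methoxy-4-triisopropylsilyloxyphenyl)tetrahydro-1H,3H-furo[3,4-c]furan-1-yl]-2,6-dimethoxyphenoxy}acetaldehyde, via vicinal diol 13 (not isolated)
Conditions: OsO4 (2 mol%), NaIO4, 2,6-lutidine, dioxane/H2O (3:1), rt
Reagents that add atoms: osmium tetroxide O=[Os](=O)(=O)=O (catalytic carrier of the new oxygen); sodium periodate [Na+].[O-]I(=O)(=O)=O (terminal oxidant that restores it)
Why: Lemieux–Johnson oxidation: catalytic OsO4 dihydroxylates the only alkene and NaIO4 cleaves the diol to the aldehyde while 2,6-lutidine buffers the medium, so the benzylic ethers and the silyl ether should survive; no stereocentre of the product is formed and the aldehyde is used at once.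

**Step 9**
Reactants: 1 vanillin
Product: 15 4-formyl-2-methoxyphenyl pivalate
Conditions: PivCl, Et3N, DMAP (cat.), CH2Cl2, 0 °C → rt
Reagents that add atoms: pivaloyl chloride CC(C)(C)C(Cl)=O
Why: DMAP-catalysed acylation of the phenol turns vanillin into a more electrophilic, non-enolisable aldehyde whose hindered ester should resist aminolysis by the proline catalyst; no stereocentre is formed.

**Step 10**
Reactants: 14 aryloxyacetaldehyde; 15 4-formyl-2-methoxyphenyl pivalate
Product: 17 erythro diol 4-[(1S,2R)-1,3-dihydroxy-2-(aryloxy)propyl]-2-methoxyphenyl pivalate (aryloxy group as in 14), via aldol aldehyde 16 (not isolated)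
Conditions: L-proline (20 mol%), 15 (5 equiv), DMF, 4 °C, 14 added by syringe pump over 24 h; then MeOH, NaBH4, −20 → 0 °C
Reagents that add atoms: none
Why: L-Proline condenses with the only enolisable partner, aldehyde 14, to an (E)-enamine whose carboxylic acid hydrogen-bonds to aldehyde 15 and delivers it to one enamine face in a closed chair-like transition state, forming the bond between the aryloxy-bearing α-carbon and the benzylic carbonyl carbon; hydrolysis releases β-hydroxy aldehyde 16, which NaBH4 reduces in the same flask before it can epimerise or revert. The closest known reaction type is the proline-catalysed direct cross-aldol of α-oxygenated acetaldehyde donors with aldehyde acceptors (enamine catalysis, anti-selective). No ring is closed. Both new stereocentres are catalyst-controlled: the (S)-configured pyrrolidine carboxylic acid fixes the enamine face (giving the R aryloxy carbon C8'' of the diol) and the hydrogen-bonded anti approach of the aldehyde fixes the S carbinol C7'', i.e. the erythro relationship, while the furofuran stereocentres lie six bonds away and should not interfere. The step needs cross- over self-aldol selectivity and anti over syn selectivity: the first should be secured because 15 cannot form an enamine, is present in excess and is activated by its pivalate while 14 is kept at low concentration, the second by the bulky 2,6-dimethoxyaryloxy group, which should enforce the (E)-enamine and the anti transition state. The near-neutral conditions should leave the pivalate, the silyl ether and the acid-sensitive benzylic ethers of the furofuran untouched.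

**Step 11**
Reactants: 17 erythro diol
Product: 19 hedyotol C, via aryl silyl ether 18 (not isolated)
Conditions: K2CO3, MeOH, rt; then TBAF, THF, 0 °C → rt; aq. NH4Cl
Reagents that add atoms: none
Why: Base-mediated methanolysis of the aryl pivalate followed by fluoride cleavage of the aryl silyl ether frees both phenols under conditions that ionise neither the benzylic ethers nor the benzylic carbinol, so no stereocentre is affected.

**Compound list**

1 | vanillin (4-hydroxy-3-methoxybenzaldehyde) | COc1cc(C=O)ccc1O | starting material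
2 | 2-(4-hydroxy-3-methoxyphenyl)-1,3-dithiane | COc1cc(C2SCCCS2)ccc1O | intermediate
3 | 2-(3-methoxy-4-triisopropylsilyloxyphenyl)-1,3-dithiane | COc1cc(C2SCCCS2)ccc1O[Si](C(C)C)(C(C)C)C(C)C | intermediate
4 | syringaldehyde (4-hydroxy-3,5-dimethoxybenzaldehyde) | COc1cc(C=O)cc(OC)c1O | starting material
5 | 4-allyloxy-3,5-dimethoxybenzaldehyde | COc1cc(C=O)cc(OC)c1OCC=C | intermediate
6 | (5R)-5-[(1R,2S,5R)-menthyloxy]furan-2(5H)-one | CC(C)[C@@H]1CC[C@@H](C)C[C@H]1O[C@@H]1OC(=O)C=C1 | starting material
7 | 2-lithio-2-(3-methoxy-4-triisopropylsilyloxyphenyl)-1,3-dithiane | COc1cc(C2([Li])SCCCS2)ccc1O[Si](C(C)C)(C(C)C)C(C)C | intermediate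
8 | lithium enolate of (4R,5R)-4-[2-(3-methoxy-4-triisopropylsilyloxyphenyl)-1,3-dithian-2-yl]-5-(l-menthyloxy)dihydrofuran-2(3H)-one | [Li]OC1=C[C@@H](C2(SCCCS2)c2ccc(O[Si](C(C)C)(C(C)C)C(C)C)c(OC)c2)[C@H](O[C@@H]2C[C@H](C)CC[C@H]2C(C)C)O1 | intermediate
9 | (3S,4R,5R)-3-[(4-allyloxy-3,5-dimethoxyphenyl)(hydroxy)methyl]-5-(l-menthyloxy)-4-[2-(3-methoxy-4-triisopropylsilyloxyphenyl)-1,3-dithian-2-yl]dihydrofuran-2(3H)-one, carbinol carbon as epimer mixture | CC(C)[C@@H]1CC[C@@H](C)C[C@H]1O[C@@H]1OC(=O)[C@H](C(O)c2cc(OC)c(OCC=C)c(OC)c2)[C@H]1C1(SCCCS1)c1ccc(O[Si](C(C)C)(C(C)C)C(C)C)c(OC)c1 | intermediate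
10 | (3S,4R,5R)-3-[(4-allyloxy-3,5-dimethoxyphenyl)(hydroxy)methyl]-5-(l-menthyloxy)-4-(3-methoxy-4-triisopropylsilyloxybenzoyl)dihydrofuran-2(3H)-one, carbinol carbon as epimer mixture | CC(C)[C@@H]1CC[C@@H](C)C[C@H]1O[C@@H]1OC(=O)[C@H](C(O)c2cc(OC)c(OCC=C)c(OC)c2)[C@H]1C(=O)c1ccc(O[Si](C(C)C)(C(C)C)C(C)C)c(OC)c1 | intermediate
11 | (2R,3R)-2-[(4-allyloxy-3,5-dimethoxyphenyl)(hydroxy)methyl]-3-[hydroxy(3-methoxy-4-triisopropylsilyloxyphenyl)methyl]butane-1,4-diol, carbinol carbons as epimer mixtures | OC[C@H](C(O)c1cc(OC)c(OCC=C)c(OC)c1)[C@H](CO)C(O)c1ccc(O[Si](C(C)C)(C(C)C)C(C)C)c(OC)c1 | intermediate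
12 | (1S,3aR,4S,6aR)-1-(4-allyloxy-3,5-dimethoxyphenyl)-4-(3-methoxy-4-triisopropylsilyloxyphenyl)tetrahydro-1H,3H-furo[3,4-c]furan | COc1cc([C@H]2OC[C@H]3[C@@H]2CO[C@@H]3c2cc(OC)c(OCC=C)c(OC)c2)ccc1O[Si](C(C)C)(C(C)C)C(C)C | intermediate
13 | 3-{4-[(1S,3aR,4S,6aR)-4-(3-methoxy-4-triisopropylsilyloxyphenyl)tetrahydro-1H,3H-furo[3,4-c]furan-1-yl]-2,6-dimethoxyphenoxy}propane-1,2-diol, C2 as epimer mixture | COc1cc([C@H]2OC[C@H]3[C@@H]2CO[C@@H]3c2cc(OC)c(OCC(O)CO)c(OC)c2)ccc1O[Si](C(C)C)(C(C)C)C(C)C | intermediate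
14 | 2-{4-[(1S,3aR,4S,6aR)-4-(3-methoxy-4-triisopropylsilyloxyphenyl)tetrahydro-1H,3H-furo[3,4-c]furan-1-yl]-2,6-dimethoxyphenoxy}acetaldehyde | COc1cc([C@H]2OC[C@H]3[C@@H]2CO[C@@H]3c2cc(OC)c(OCC=O)c(OC)c2)ccc1O[Si](C(C)C)(C(C)C)C(C)C | intermediate
15 | 4-formyl-2-methoxyphenyl pivalate | COc1cc(C=O)ccc1OC(=O)C(C)(C)C | intermediate
16 | 4-[(1S,2S)-1-hydroxy-3-oxo-2-{4-[(1S,3aR,4S,6aR)-4-(3-methoxy-4-triisopropylsilyloxyphenyl)tetrahydro-1H,3H-furo[3,4-c]furan-1-yl]-2,6-dimethoxyphenoxy}propyl]-2-methoxyphenyl pivalate | COc1cc([C@H]2OC[C@H]3[C@@H]2CO[C@@H]3c2cc(OC)c(O[C@H](C=O)[C@@H](O)c3ccc(OC(=O)C(C)(C)C)c(OC)c3)c(OC)c2)ccc1O[Si](C(C)C)(C(C)C)C(C)C | intermediate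
17 | 4-[(1S,2R)-1,3-dihydroxy-2-{4-[(1S,3aR,4S,6aR)-4-(3-methoxy-4-triisopropylsilyloxyphenyl)tetrahydro-1H,3H-furo[3,4-c]furan-1-yl]-2,6-dimethoxyphenoxy}propyl]-2-methoxyphenyl pivalate | COc1cc([C@H]2OC[C@H]3[C@@H]2CO[C@@H]3c2cc(OC)c(O[C@H](CO)[C@@H](O)c3ccc(OC(=O)C(C)(C)C)c(OC)c3)c(OC)c2)ccc1O[Si](C(C)C)(C(C)C)C(C)C | intermediate
18 | 4-[(1S,2R)-1,3-dihydroxy-2-{4-[(1S,3aR,4S,6aR)-4-(3-methoxy-4-triisopropylsilyloxyphenyl)tetrahydro-1H,3H-furo[3,4-c]furan-1-yl]-2,6-dimethoxyphenoxy}propyl]-2-methoxyphenol | COc1cc([C@H]2OC[C@H]3[C@@H]2CO[C@@H]3c2cc(OC)c(O[C@H](CO)[C@@H](O)c3ccc(O)c(OC)c3)c(OC)c2)ccc1O[Si](C(C)C)(C(C)C)C(C)C | intermediate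
19 | hedyotol C, 4-[(1S,2R)-1,3-dihydroxy-2-{4-[(1S,3aR,4S,6aR)-4-(4-hydroxy-3-methoxyphenyl)tetrahydro-1H,3H-furo[3,4-c]furan-1-yl]-2,6-dimethoxyphenoxy}propyl]-2-methoxyphenol | COc1cc([C@H]2OC[C@H]3[C@@H]2CO[C@@H]3c2cc(OC)c(O[C@H](CO)[C@@H](O)c3ccc(O)c(OC)c3)c(OC)c2)ccc1O | target

**Step count and risks**

Total step count: 11. Longest linear sequence: 9 steps (steps 1, 2, 4, 5, 6, 7, 8, 10, 11 from vanillin).

Steps most likely to fail:

Step 10. The enamine aldol may suffer from self-aldolisation of the α-aryloxy aldehyde, sluggish addition to the still fairly electron-rich acceptor, or weak anti/syn discrimination. The fallback makes the same bond by a stoichiometric auxiliary-controlled anti-aldol. It sets out from 14: Pinnick oxidation (NaClO2, NaH2PO4, 2-methyl-2-butene, t-BuOH/H2O) gives the aryloxyacetic acid F1. Coupling with (R)-4-benzyl-oxazolidin-2-one (DCC, DMAP, CH2Cl2) gives the N-acyl oxazolidinone F2. The MgCl2-catalysed direct anti-aldol of N-acyl oxazolidinones with aromatic aldehydes (MgCl2 20 mol%, Et3N, TMSCl, EtOAc, rt) with 15 should then proceed through the chelated (Z)-magnesium enolate, attacked on the face remote from the benzyl group, to give the silylated anti adduct F3. Citric acid in MeOH desilylates it to the β-hydroxy imide F4, and NaBH4 in THF/H2O cleaves the auxiliary reductively, coming back to the route at 17.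

Step 7. The mesylate-triggered closure may fail to converge if a primary mesylate is displaced by the carbinol oxygen with retention at the benzylic carbon, or if the tetraol is over-sulfonylated. The fallback abandons sulfonate activation for Brønsted-acid ionisation. It sets out from 11: catalytic 10-camphorsulfonic acid in CH2Cl2 at 0 °C should ionise only the two benzylic carbinols, so that no primary leaving group is ever present and both carbinol configurations are erased in the cations before exo capture. It comes back to the route at 12 and makes no new compound (F0).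

Step 5. The freshly unmasked aroyl ketone sits next to the acetal-lactone, so β-elimination of the lactone oxygen, retro-aldol cleavage or epimerisation at C8 may intervene. The fallback changes the order of events so that the ketone never coexists with the lactone. It sets out from 9: LiAlH4 in THF first reduces the lactone and expels menthol to give the dithiane triol F5. MeI/CaCO3 in aqueous MeCN then unmasks the ketone to the keto triol F6 (expected to rest as its cyclic hemiketal), and NaBH4 in MeOH reduces it, coming back to the route at 11.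

**Further compounds**

F1 | step 10 | 2-{4-[(1S,3aR,4S,6aR)-4-(3-methoxy-4-triisopropylsilyloxyphenyl)tetrahydro-1H,3H-furo[3,4-c]furan-1-yl]-2,6-dimethoxyphenoxy}acetic acid | COc1cc([C@H]2OC[C@H]3[C@@H]2CO[C@@H]3c2cc(OC)c(OCC(O)=O)c(OC)c2)ccc1O[Si](C(C)C)(C(C)C)C(C)C
F2 | step 10 | (R)-4-benzyl-3-(2-{4-[(1S,3aR,4S,6aR)-4-(3-methoxy-4-triisopropylsilyloxyphenyl)tetrahydro-1H,3H-furo[3,4-c]furan-1-yl]-2,6-dimethoxyphenoxy}acetyl)oxazolidin-2-one | COc1cc([C@H]2OC[C@H]3[C@@H]2CO[C@@H]3c2cc(OC)c(OCC(=O)N3[C@H](Cc4ccccc4)COC3=O)c(OC)c2)ccc1O[Si](C(C)C)(C(C)C)C(C)C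
F3 | step 10 | O-trimethylsilyl anti-aldol imide, 4-[(1S,2S)-3-[(R)-4-benzyl-2-oxooxazolidin-3-yl]-3-oxo-2-(aryloxy)-1-(trimethylsilyloxy)propyl]-2-methoxyphenyl pivalate (aryloxy group as in 14) | COc1cc([C@H]2OC[C@H]3[C@@H]2CO[C@@H]3c2cc(OC)c(O[C@H](C(=O)N3[C@H](Cc4ccccc4)COC3=O)[C@@H](O[Si](C)(C)C)c3ccc(OC(=O)C(C)(C)C)c(OC)c3)c(OC)c2)ccc1O[Si](C(C)C)(C(C)C)C(C)C
F4 | step 10 | anti-aldol β-hydroxy imide, 4-[(1S,2S)-3-[(R)-4-benzyl-2-oxooxazolidin-3-yl]-1-hydroxy-3-oxo-2-(aryloxy)propyl]-2-methoxyphenyl pivalate (aryloxy group as in 14) | COc1cc([C@H]2OC[C@H]3[C@@H]2CO[C@@H]3c2cc(OC)c(O[C@H](C(=O)N3[C@H](Cc4ccccc4)COC3=O)[C@@H](O)c3ccc(OC(=O)C(C)(C)C)c(OC)c3)c(OC)c2)ccc1O[Si](C(C)C)(C(C)C)C(C)C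
F0 | step 7 | none | none
F5 | step 5 | (2R,3R)-2-[(4-allyloxy-3,5-dimethoxyphenyl)(hydroxy)methyl]-3-[2-(3-methoxy-4-triisopropylsilyloxyphenyl)-1,3-dithian-2-yl]butane-1,4-diol, carbinol carbon as epimer mixture | OC[C@H](C(O)c1cc(OC)c(OCC=C)c(OC)c1)[C@H](CO)C1(SCCCS1)c1ccc(O[Si](C(C)C)(C(C)C)C(C)C)c(OC)c1
F6 | step 5 | (2R,3R)-3-[(4-allyloxy-3,5-dimethoxyphenyl)(hydroxy)methyl]-4-hydroxy-2-(hydroxymethyl)-1-(3-methoxy-4-triisopropylsilyloxyphenyl)butan-1-one, carbinol carbon as epimer mixture | OC[C@H](C(O)c1cc(OC)c(OCC=C)c(OC)c1)[C@H](CO)C(=O)c1ccc(O[Si](C(C)C)(C(C)C)C(C)C)c(OC)c1
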